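Compound numbers are fixed by the steps further down and are used throughout. Geranyl = (2E)-3,7-dimethylocta-2,6-dien-1-yl; TIPS = triisopropylsilyl; TBS = tert-butyldimethylsilyl.

## The problem

- Target 17 is an isoflavanone: a chroman-4-one (rings A and C fused along C4a–C8a) that carries ring B on C3.
- C3 is the only stereocentre. It is tertiary, benzylic and α to the C4 ketone, so no other element of the molecule can control it and it is lost through the enol under base or strong Lewis acid. It must be set by an external chiral agent, late, and kept under near-neutral conditions afterwards.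
- Ring B is 1,2,3,4-tetrasubstituted, with the geranyl chain on C3′ between the free 2′-OH and the 4′-OMe. This pattern has to be built by directed chemistry, not by electrophilic substitution.
- The two trisubstituted alkenes of the chain rule out hydrogenolysis, ozonolysis and electrophilic halogenation. Protic or strong Lewis acids add the 2′-OH across the chain.
- Three phenols (the chelated 5-OH, 7-OH and 2′-OH) must be freed at the end while the 4′-methyl ether stays.
- The feature that opens the key step: C2 is a methylene bound only to O1 and C3, so it is a ring A methoxy carbon in disguise. Ring A has the phloroglucinol pattern, so the oxygens on C5 and C8a are equivalent in a 2,6-dimethoxyaryl ketone. A carbene at C3 can then form C2–C3, close ring C and set C3 in one event.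

## Retrosynthesis

**17 to 16 to 15 (O–Si and O–CH3 bonds only).** The 7-O and 2′-O are traced back to TIPS ethers and the 5-OH to a methyl ether, giving 15 via 16. The 5-methyl ether is the twin of the methoxy group that becomes C2. It is the only methoxy peri to the ketone, so chelation tells it apart from the 4′-OMe. The 2′-O must carry a group with no C–H next to oxygen, otherwise the carbene of the key step would insert there and form a benzofuran. The silyl group also keeps this phenol away from the geranyl chain during the Lewis acid step. The forward reactions must not epimerize C3.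

**15 to 14 (C2–C3).** Cutting C2–C3 removes ring C and the stereocentre together and leaves the acyclic, achiral diazo ketone 14 with a symmetric ring A. The neighbouring cuts (O1–C2, C3–C4, C4–C4a, C3–C1′) all need C3 to be made in a separate step or expose it to base during ring closure. The forward step asks a rhodium carbene at C3 to insert into a methoxy C–H bond with face control by the catalyst.

**14 to 13 (C=N2).** The diazo group is traced to the methylene of deoxybenzoin 13. This CH2 is flanked by an aryl ring and a ketone and is acidic enough for direct diazo transfer. The forward step needs a non-nucleophilic base that leaves the aryl silyl ethers alone.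

**13 to 11 and 7 (the CH2–CO bond, C3–C4 of the later chromanone).** This cut gives two non-enolizable benzaldehyde-level pieces, the aldehyde 7 and the α-aminophosphonate 11, which is an acyl anion equivalent of ring A. Cutting the CO–aryl bond would need an acid-mediated acylation of ring A, with regiochemical ambiguity and danger to the geranyl chain. Cutting the aryl–CH2 bond would need a ring B halide, which cannot be made by electrophilic halogenation next to the alkenes. The forward reaction is a Horner–Wadsworth–Emmons olefination to enamine 12 followed by hydrolysis.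

**11 to 9 to 8 (C–P, C–N, O–Si).** The aminophosphonate 11 comes from aldehyde 9, aniline and diphenyl phosphite by way of imine 10. Aldehyde 9 is the TIPS ether of commercial 4-hydroxy-2,6-dimethoxybenzaldehyde 8, which already holds the symmetric ring A.

**7 to 6 to 5 (O–Si, then the aryl–CHO bond).** The formyl carbon of 6 is removed to give phenol 5. Its hydroxyl directs formylation to the only free ortho position, which is the one needed. This avoids a second lithiation next to the acidic benzylic-allylic CH2 of the chain.

**5 to 4 to 1 and 2 (O–CH3, then the aryl–geranyl bond).** Phenol 5 is the mono-demethylation product of the symmetric diether 4. The geranyl group of 4 is attached by lithiation of 1,3-dimethoxybenzene 1 between its methoxy groups (aryllithium 3) and alkylation with geranyl bromide 2. Direct C-geranylation of a resorcinol aldehyde would suffer from C/O and positional mixtures, and a Claisen route would deliver the branched allyl isomer.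

## Roads not taken

**Alternative 1:** ring A is folded, not bought; the cut is C4a–C8a.
- Forward step: the dioxinone-capped polyketone A1 is heated in methanol (loss of acetone, ketene capture as the C8a methyl ester). Mg(OMe)2 in the same pot makes C4a attack the ester carbon, and enolization gives the acylphloroglucinol A2.
- Merits: the 5-OH and 7-OH arrive free, so no late demethylation is needed, and the chemistry mirrors the biosynthesis.
- Weak points: A2 is racemic and ring C is still open. O1–C2 must be closed afterwards and C3 set in a further operation. C3 sits between an arene and a ketone during a basic magnesium methoxide step, so no configuration could be carried through it. The chain of A1 needs several dianion acylations and can also fold by aldol paths.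
- Comparison: this road is better in the final oxygenation state of ring A. It is longer, gives no absolute configuration, and builds the cheap part (ring A can be bought as 8). The chosen plan sets against it one step that closes ring C and sets C3, at the price of one demethylation (step 10).

**Alternative 2:** the cut is C3–C4.
- Forward step: in sulfone A3, base expels the arylsulfonyl group as sulfinate. This turns ring B into a quinone methide-type acceptor with C3 as the exocyclic carbon. A chiral triazolylidene converts the ring A aldehyde into an acyl anion equivalent that adds to C3, closing ring C and giving A4.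
- Merits: it also joins ring closure and asymmetric induction in one catalytic step. The 2′-OH emerges free, and only silyl ethers remain, so one fluoride treatment finishes and no Lewis acid meets the geranyl phenol. Carbene-catalysed intramolecular acyl anion additions to chroman-4-ones are established, which the insertion of step 9 is not.
- Weak points: the base that unmasks the acceptor stays in contact with the product, whose C3–H is acidic and flanked by a free ortho phenol, so the configuration is at risk in the step that creates it. The aldehyde is electron-rich and flanked by two ortho oxygens, which slows formation of the acyl anion equivalent. A3 carries a free phenol and a secondary benzylic sulfone through its own synthesis.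
- Comparison: this road is ahead in deprotection economy (one step against two) and in precedent for the ring-forming step. The chosen plan sets against it base-free, neutral conditions when C3 is formed, and a precursor (14) reached from two aldehydes in three steps.

**Alternative 3:** the cut is C4–C4a.
- Forward step: iodide A5, whose C3 configuration comes from a lipase desymmetrization several steps earlier, undergoes iodine–magnesium exchange with i-PrMgCl·LiCl. The arylmagnesium attacks the Weinreb amide (Parham-type cyclization), and the chelated tetrahedral intermediate gives A6 on cold acidic quench.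
- Merits: every step is known chemistry. The stereocentre comes from a dependable enzymatic step that can be checked early. All phenols are silyl ethers, so one fluoride step completes the synthesis. In certainty of ring closure and in deprotection this road is better than the chosen one.
- Weak points: C3–H of A5 is α to an amide and an arene and β to an aryloxy leaving group, so the basic magnesium reagents can epimerize it or eliminate the phenoxide before cyclization. The sequence is long and linear, and the geranyl group must survive all of it.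
- Comparison: the chosen plan offers about half the step count, convergence, and creation of C3 only three steps from the end under neutral conditions. It pays with the uncertainty of an unprecedented insertion, for which a known-chemistry fallback is given.

Key step: step 9

Assumption: the enantiomer of the tert-leucinate catalyst is taken to be the one that delivers the (3S) ketone 15.

## Route

Step 1
Reactants: 1 1,3-dimethoxybenzene; 2 geranyl bromide
Product: 4 2-geranyl-1,3-dimethoxybenzene, via 2,6-dimethoxyphenyllithium 3 (not isolated)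
Conditions: n-BuLi, THF, 0 °C to rt; then 2, −78 °C to rt
Reagents that add atoms: none
Why: Directed ortho-lithiation between the two methoxy groups (the most acidic ring position), then SN2 alkylation of the aryllithium by the primary allylic bromide; the E alkene is untouched.

Step 2
Reactants: 4 2-geranyl-1,3-dimethoxybenzene
Product: 5 2-geranyl-3-methoxyphenol
Conditions: NaSEt, DMF, 120 °C; aq. NH4Cl work-up
Reagents that add atoms: none
Why: Nucleophilic demethylation (SN2 of thiolate at a methyl carbon); the two methoxy groups are equivalent and the phenoxide formed deactivates the ring towards a second cleavage; basic conditions spare the alkenes.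

Step 3
Reactants: 5 2-geranyl-3-methoxyphenol
Product: 6 3-geranyl-2-hydroxy-4-methoxybenzaldehyde
Conditions: MgCl2, Et3N, (CH2O)n, MeCN, 80 °C
Reagents that add atoms: formaldehyde (from paraformaldehyde), C=O
Why: Casnati–Skattebøl ortho-formylation: the magnesium phenoxide delivers formaldehyde to the only free ortho position and a second formaldehyde oxidizes the benzylic alkoxide by hydride transfer; the non-acidic medium spares the geranyl chain.

Step 4
Reactants: 6 3-geranyl-2-hydroxy-4-methoxybenzaldehyde
Product: 7 3-geranyl-4-methoxy-2-(triisopropylsilyloxy)benzaldehyde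
Conditions: TIPSOTf, 2,6-lutidine, CH2Cl2, 0 °C to rt
Reagents that add atoms: triisopropylsilyl triflate, CC(C)[Si](OS(=O)(=O)C(F)(F)F)(C(C)C)C(C)C
Why: O-silylation of a hindered, hydrogen-bonded phenol with a silyl triflate; TIPS is chosen because it has no C–H next to oxygen for the later carbene and resists the bases of steps 7 and 8.

Step 5
Reactants: 8 4-hydroxy-2,6-dimethoxybenzaldehyde
Product: 9 2,6-dimethoxy-4-(triisopropylsilyloxy)benzaldehyde
Conditions: TIPSCl, imidazole, DMF, rt
Reagents that add atoms: triisopropylsilyl chloride, CC(C)[Si](Cl)(C(C)C)C(C)C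
Why: Standard silylation of an acidic, unhindered phenol.

Step 6
Reactants: 9 2,6-dimethoxy-4-(triisopropylsilyloxy)benzaldehyde
Product: 11 diphenyl {anilino[2,6-dimethoxy-4-(triisopropylsilyloxy)phenyl]methyl}phosphonate (racemic), via N-phenyl aldimine 10 (not isolated)
Conditions: PhNH2, 4 Å MS, toluene, 50 °C; then (PhO)2P(O)H, rt
Reagents that add atoms: aniline, Nc1ccccc1; diphenyl phosphite, O=[PH](Oc1ccccc1)Oc1ccccc1
Why: Kabachnik–Fields reaction (imine formation, then Pudovik addition of the phosphite to C=N); the stereocentre formed is lost in step 7.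

Step 7
Reactants: 11 diphenyl {anilino[2,6-dimethoxy-4-(triisopropylsilyloxy)phenyl]methyl}phosphonate; 7 3-geranyl-4-methoxy-2-(triisopropylsilyloxy)benzaldehyde
Product: 13 1-[2,6-dimethoxy-4-(triisopropylsilyloxy)phenyl]-2-[3-geranyl-4-methoxy-2-(triisopropylsilyloxy)phenyl]ethan-1-one, via N-phenyl enamine 12 (not isolated)
Conditions: NaH, THF, 0 °C to rt; then 1 M aq. HCl, THF, rt
Reagents that add atoms: water, O
Why: Horner–Wadsworth–Emmons olefination of the α-aminophosphonate carbanion (an acyl anion equivalent of 9) with the non-enolizable aldehyde 7 gives enamine 12, which dilute acid hydrolyses to the deoxybenzoin; the aprotic base spares the aryl silyl ethers.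

Step 8
Reactants: 13 1-[2,6-dimethoxy-4-(triisopropylsilyloxy)phenyl]-2-[3-geranyl-4-methoxy-2-(triisopropylsilyloxy)phenyl]ethan-1-one
Product: 14 2-diazo-1-[2,6-dimethoxy-4-(triisopropylsilyloxy)phenyl]-2-[3-geranyl-4-methoxy-2-(triisopropylsilyloxy)phenyl]ethan-1-one
Conditions: p-ABSA, DBU, MeCN, 0 °C to rt
Reagents that add atoms: 4-acetamidobenzenesulfonyl azide (p-ABSA), CC(=O)Nc1ccc(S(=O)(=O)N=[N+]=[N-])cc1
Why: Regitz diazo transfer to a benzyl ketone, whose CH2 is acidic enough for direct transfer with an amidine base.

Step 9
Reactants: 14 2-diazo-1-[2,6-dimethoxy-4-(triisopropylsilyloxy)phenyl]-2-[3-geranyl-4-methoxy-2-(triisopropylsilyloxy)phenyl]ethan-1-one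
Product: 15 (3S)-5-methoxy-7-(triisopropylsilyloxy)-3-[3-geranyl-4-methoxy-2-(triisopropylsilyloxy)phenyl]chroman-4-one
Conditions: Rh2(PTTL)4 (dirhodium tetrakis[N-phthaloyl-tert-leucinate], 2 mol %) of the handedness required for (3S)-15, 4 Å MS, CH2Cl2, rt, slow addition of 14 (final 0.01 M)
Reagents that add atoms: none
Why: Proposed new method: the divalent rhodium carboxylate dimer takes N2 from 14 and gives an electrophilic aryl(acyl) carbene at C3, which takes up a hydride-like hydrogen from an O-methyl C–H of ring A while C2–C3 forms in the same concerted three-centre event (six-membered transition state, 1,6 insertion). The closest known reaction types are the chiral dirhodium carboxylate-catalysed 1,6 C–H insertion of 2-alkoxyaryl diazo ketones next to the ether oxygen (chroman-4-ones), the insertion of aryl-substituted rhodium carbenes into methyl ether C–H bonds, and C–H insertion of α-aryl-α-diazo ketones; an aryl ketone carbene acting on a methoxy group has not been shown. Ring C closes by C–C bond formation between the carbene carbon and the methyl carbon, the new ring holding C3, C4, C4a, C8a, O1 and C2. C3 is the only new stereocentre and is set by the catalyst alone: the phthalimido walls of the tert-leucinate ligands leave one face of the carbene open to the approaching C–H bond. Rotation about the aryl–carbonyl bond interchanges the two methoxy groups, so both give the same product. The ketone is twisted out of the plane of ring A by its two ortho substituents, so the methoxy oxygens keep their donor strength towards the C–H bonds and the methyl groups lie over the carbene carbon. Insertion must beat ylide formation at the methoxy oxygen (reversible, since a methyl group migrates poorly), Wolff rearrangement, insertion on the ring B side (excluded because the 2′-silyl ether has no C–H next to oxygen and its oxygen cannot reach the carbene) and reaction with the geranyl alkenes (trisubstituted, meta on ring B, reachable only between molecules and held back by slow addition at high dilution). The medium is neutral and aprotic, so the new α-aryl ketone centre should not epimerize.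

Step 10
Reactants: 15 (3S)-5-methoxy-7-(triisopropylsilyloxy)-3-[3-geranyl-4-methoxy-2-(triisopropylsilyloxy)phenyl]chroman-4-one
Product: 16 (3S)-5-hydroxy-7-(triisopropylsilyloxy)-3-[3-geranyl-4-methoxy-2-(triisopropylsilyloxy)phenyl]chroman-4-one
Conditions: MgI2·OEt2, toluene/Et2O, 40 °C; aq. NH4Cl work-up
Reagents that add atoms: none
Why: Chelation-assisted ether cleavage: magnesium binds the C4 carbonyl and the peri C5 oxygen and iodide removes that methyl group by SN2; the 4′-OMe cannot chelate, the silyl ethers keep the 2′-oxygen off the geranyl chain, and no base stronger than iodide is present to enolize C3.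

Step 11
Reactants: 16 (3S)-5-hydroxy-7-(triisopropylsilyloxy)-3-[3-geranyl-4-methoxy-2-(triisopropylsilyloxy)phenyl]chroman-4-one
Product: 17 (3S)-5,7-dihydroxy-3-(3-geranyl-2-hydroxy-4-methoxyphenyl)chroman-4-one (target)
Conditions: Et3N·3HF, THF, 0 °C to rt
Reagents that add atoms: none
Why: Fluoride cleavage of both aryl silyl ethers in a buffered, slightly acidic medium, which avoids phenoxide-mediated enolization at C3 and acid-mediated cyclization of the geranyl chain.

## Compound list

1 | 1,3-dimethoxybenzene | COc1cccc(OC)c1 | starting material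
2 | geranyl bromide, (2E)-1-bromo-3,7-dimethylocta-2,6-diene | CC(C)=CCC/C(C)=C/CBr | starting material
3 | 2,6-dimethoxyphenyllithium | [Li]c1c(OC)cccc1OC | intermediate (not isolated)
4 | 2-geranyl-1,3-dimethoxybenzene | COc1cccc(OC)c1C/C=C(\C)CCC=C(C)C | intermediate
5 | 2-geranyl-3-methoxyphenol | COc1cccc(O)c1C/C=C(\C)CCC=C(C)C | intermediate
6 | 3-geranyl-2-hydroxy-4-methoxybenzaldehyde | COc1ccc(C=O)c(O)c1C/C=C(\C)CCC=C(C)C | intermediate
7 | 3-geranyl-4-methoxy-2-(triisopropylsilyloxy)benzaldehyde | COc1ccc(C=O)c(O[Si](C(C)C)(C(C)C)C(C)C)c1C/C=C(\C)CCC=C(C)C | intermediate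
8 | 4-hydroxy-2,6-dimethoxybenzaldehyde | COc1cc(O)cc(OC)c1C=O | starting material
9 | 2,6-dimethoxy-4-(triisopropylsilyloxy)benzaldehyde | COc1cc(O[Si](C(C)C)(C(C)C)C(C)C)cc(OC)c1C=O | intermediate
10 | (E)-N-[2,6-dimethoxy-4-(triisopropylsilyloxy)benzylidene]aniline | COc1cc(O[Si](C(C)C)(C(C)C)C(C)C)cc(OC)c1/C=N/c1ccccc1 | intermediate (not isolated)
11 | diphenyl {anilino[2,6-dimethoxy-4-(triisopropylsilyloxy)phenyl]methyl}phosphonate (racemic) | COc1cc(O[Si](C(C)C)(C(C)C)C(C)C)cc(OC)c1C(Nc1ccccc1)P(=O)(Oc1ccccc1)Oc1ccccc1 | intermediate
12 | N-{1-[2,6-dimethoxy-4-(triisopropylsilyloxy)phenyl]-2-[3-geranyl-4-methoxy-2-(triisopropylsilyloxy)phenyl]ethenyl}aniline (enamine, alkene isomers in equilibrium with the ketimine) | COc1ccc(C=C(Nc2ccccc2)c2c(OC)cc(O[Si](C(C)C)(C(C)C)C(C)C)cc2OC)c(O[Si](C(C)C)(C(C)C)C(C)C)c1C/C=C(\C)CCC=C(C)C | intermediate (not isolated)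
13 | 1-[2,6-dimethoxy-4-(triisopropylsilyloxy)phenyl]-2-[3-geranyl-4-methoxy-2-(triisopropylsilyloxy)phenyl]ethan-1-one | COc1ccc(CC(=O)c2c(OC)cc(O[Si](C(C)C)(C(C)C)C(C)C)cc2OC)c(O[Si](C(C)C)(C(C)C)C(C)C)c1C/C=C(\C)CCC=C(C)C | intermediate
14 | 2-diazo-1-[2,6-dimethoxy-4-(triisopropylsilyloxy)phenyl]-2-[3-geranyl-4-methoxy-2-(triisopropylsilyloxy)phenyl]ethan-1-one | COc1ccc(C(=[N+]=[N-])C(=O)c2c(OC)cc(O[Si](C(C)C)(C(C)C)C(C)C)cc2OC)c(O[Si](C(C)C)(C(C)C)C(C)C)c1C/C=C(\C)CCC=C(C)C | intermediate
15 | (3S)-5-methoxy-7-(triisopropylsilyloxy)-3-[3-geranyl-4-methoxy-2-(triisopropylsilyloxy)phenyl]chroman-4-one | COc1ccc([C@H]2COc3cc(O[Si](C(C)C)(C(C)C)C(C)C)cc(OC)c3C2=O)c(O[Si](C(C)C)(C(C)C)C(C)C)c1C/C=C(\C)CCC=C(C)C | intermediate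
16 | (3S)-5-hydroxy-7-(triisopropylsilyloxy)-3-[3-geranyl-4-methoxy-2-(triisopropylsilyloxy)phenyl]chroman-4-one | COc1ccc([C@H]2COc3cc(O[Si](C(C)C)(C(C)C)C(C)C)cc(O)c3C2=O)c(O[Si](C(C)C)(C(C)C)C(C)C)c1C/C=C(\C)CCC=C(C)C | intermediate
17 | (3S)-5,7-dihydroxy-3-(3-geranyl-2-hydroxy-4-methoxyphenyl)chroman-4-one (CNP0303304.1) | COc1ccc([C@H]2COc3cc(O)cc(O)c3C2=O)c(O)c1C/C=C(\C)CCC=C(C)C | target

## Step count and risks

Total steps: 11. Longest linear sequence: 9 steps (from 1 through steps 1–4 and 7–11); the ring A branch (steps 5 and 6) joins at step 7.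

**Step 9 (key step, proposed new method).**
- What may go wrong: attack of the carbene on a methoxy oxygen followed by loss of the methyl group (closure to a five-membered benzofuranone) or a Wolff-type aryl shift could outrun insertion into a primary C–H bond. The face selectivity on a carbene whose aryl group carries a bulky ortho substituent may also be poor.
- Fallback (known chemistry, from 13 back to 15):
  - 13 is mono-demethylated with MgI2·OEt2 under chelation by the ketone to give 1-[2-hydroxy-6-methoxy-4-(triisopropylsilyloxy)phenyl]-2-[3-geranyl-4-methoxy-2-(triisopropylsilyloxy)phenyl]ethan-1-one F1.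
  - Heating with paraformaldehyde and diethylamine in methanol (Mannich reaction, loss of the amine to the enone, oxa-Michael closure) should give racemic 5-methoxy-7-(triisopropylsilyloxy)-3-[3-geranyl-4-methoxy-2-(triisopropylsilyloxy)phenyl]chroman-4-one F2.
  - Asymmetric transfer hydrogenation with dynamic kinetic resolution (RuCl[(S,S)-TsDPEN](p-cymene), HCO2H/Et3N, EtOAc) is used next. The amine racemizes C3 faster than the ketone is reduced, and by the usual model for aryl ketones this should give the cis alcohol (3S,4S)-5-methoxy-7-(triisopropylsilyloxy)-3-[3-geranyl-4-methoxy-2-(triisopropylsilyloxy)phenyl]chroman-4-ol F3. The (R,R) catalyst is used if the sense is opposite.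
  - Dess–Martin oxidation under NaHCO3 buffering returns to 15.

**Step 7.**
- What may go wrong: the anion of the electron-rich aminophosphonate may lose phosphite (retro-Pudovik) instead of adding to the hindered aldehyde, or hydrolysis of the congested ketimine may stall.
- Fallback (from 7 back to 13):
  - Wittig reaction of 7 with the ylide from (methoxymethyl)triphenylphosphonium chloride and KHMDS gives the enol ether 2-geranyl-1-methoxy-4-(2-methoxyethenyl)-3-(triisopropylsilyloxy)benzene F4 (E/Z mixture).
  - Brief hydrolysis with aqueous HCl in THF gives 2-[3-geranyl-4-methoxy-2-(triisopropylsilyloxy)phenyl]acetaldehyde F5.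
  - Separately, 3,5-dimethoxyphenol is silylated (TIPSCl, imidazole) to 3,5-dimethoxy-1-(triisopropylsilyloxy)benzene F6.
  - n-BuLi deprotonates F6 between the methoxy groups (the silyloxy flank is blocked by the bulky silyl group) to give 2,6-dimethoxy-4-(triisopropylsilyloxy)phenyllithium F7.
  - Transmetalation with CeCl3, to suppress enolization of the aldehyde, and addition to F5 at −78 °C give 1-[2,6-dimethoxy-4-(triisopropylsilyloxy)phenyl]-2-[3-geranyl-4-methoxy-2-(triisopropylsilyloxy)phenyl]ethan-1-ol F8.
  - Dess–Martin oxidation returns to 13.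

**Step 8.**
- What may go wrong: slow or incomplete deprotonation of the crowded CH2 (between a twisted aryl ketone and an ortho-silyloxy arene) lets the sulfonyl azide decompose, or prolonged contact with DBU loosens an aryl silyl ether.
- Fallback (from 13 back to 14): the lithium enolate of 13 (LiHMDS, THF, −78 °C) is C-acylated with 2,2,2-trifluoroethyl trifluoroacetate to give 4,4,4-trifluoro-1-[2,6-dimethoxy-4-(triisopropylsilyloxy)phenyl]-2-[3-geranyl-4-methoxy-2-(triisopropylsilyloxy)phenyl]butane-1,3-dione F9. MsN3, Et3N and water in MeCN then transfer the diazo group with loss of the trifluoroacetyl group (detrifluoroacetylative diazo transfer), giving 14.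

**Step 10.**
- What may go wrong: epimerization at C3 through a magnesium enolate during the Lewis acid treatment, or incomplete cleavage if the temperature is kept low to protect the geranyl chain.
- Fallback (from 16 to 17, re-setting C3 in place of preserving it):
  - 16 of eroded configuration is silylated at the chelated phenol (TBSOTf, 2,6-lutidine) to give 5-(tert-butyldimethylsilyloxy)-7-(triisopropylsilyloxy)-3-[3-geranyl-4-methoxy-2-(triisopropylsilyloxy)phenyl]chroman-4-one F10.
  - Transfer hydrogenation with dynamic kinetic resolution (RuCl[(S,S)-TsDPEN](p-cymene), HCO2H/Et3N) funnels both C3 epimers into the cis alcohol (3S,4S)-5-(tert-butyldimethylsilyloxy)-7-(triisopropylsilyloxy)-3-[3-geranyl-4-methoxy-2-(triisopropylsilyloxy)phenyl]chroman-4-ol F11.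
  - Dess–Martin oxidation gives (3S)-5-(tert-butyldimethylsilyloxy)-7-(triisopropylsilyloxy)-3-[3-geranyl-4-methoxy-2-(triisopropylsilyloxy)phenyl]chroman-4-one F12.
  - Et3N·3HF removes all three silyl groups to give 17.

## Further compounds

F1 | step 9 | 1-[2-hydroxy-6-methoxy-4-(triisopropylsilyloxy)phenyl]-2-[3-geranyl-4-methoxy-2-(triisopropylsilyloxy)phenyl]ethan-1-one | COc1ccc(CC(=O)c2c(O)cc(O[Si](C(C)C)(C(C)C)C(C)C)cc2OC)c(O[Si](C(C)C)(C(C)C)C(C)C)c1C/C=C(\C)CCC=C(C)C
F2 | step 9 | 5-methoxy-7-(triisopropylsilyloxy)-3-[3-geranyl-4-methoxy-2-(triisopropylsilyloxy)phenyl]chroman-4-one (racemic) | COc1ccc(C2COc3cc(O[Si](C(C)C)(C(C)C)C(C)C)cc(OC)c3C2=O)c(O[Si](C(C)C)(C(C)C)C(C)C)c1C/C=C(\C)CCC=C(C)C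
F3 | step 9 | (3S,4S)-5-methoxy-7-(triisopropylsilyloxy)-3-[3-geranyl-4-methoxy-2-(triisopropylsilyloxy)phenyl]chroman-4-ol | COc1ccc([C@H]2COc3cc(O[Si](C(C)C)(C(C)C)C(C)C)cc(OC)c3[C@H]2O)c(O[Si](C(C)C)(C(C)C)C(C)C)c1C/C=C(\C)CCC=C(C)C
F4 | step 7 | 2-geranyl-1-methoxy-4-(2-methoxyethenyl)-3-(triisopropylsilyloxy)benzene (E/Z mixture) | COC=Cc1ccc(OC)c(C/C=C(\C)CCC=C(C)C)c1O[Si](C(C)C)(C(C)C)C(C)C
F5 | step 7 | 2-[3-geranyl-4-methoxy-2-(triisopropylsilyloxy)phenyl]acetaldehyde | O=CCc1ccc(OC)c(C/C=C(\C)CCC=C(C)C)c1O[Si](C(C)C)(C(C)C)C(C)C
F6 | step 7 | 3,5-dimethoxy-1-(triisopropylsilyloxy)benzene | COc1cc(O[Si](C(C)C)(C(C)C)C(C)C)cc(OC)c1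
F7 | step 7 | 2,6-dimethoxy-4-(triisopropylsilyloxy)phenyllithium | [Li]c1c(OC)cc(O[Si](C(C)C)(C(C)C)C(C)C)cc1OC
F8 | step 7 | 1-[2,6-dimethoxy-4-(triisopropylsilyloxy)phenyl]-2-[3-geranyl-4-methoxy-2-(triisopropylsilyloxy)phenyl]ethan-1-ol (racemic) | COc1ccc(CC(O)c2c(OC)cc(O[Si](C(C)C)(C(C)C)C(C)C)cc2OC)c(O[Si](C(C)C)(C(C)C)C(C)C)c1C/C=C(\C)CCC=C(C)C
F9 | step 8 | 4,4,4-trifluoro-1-[2,6-dimethoxy-4-(triisopropylsilyloxy)phenyl]-2-[3-geranyl-4-methoxy-2-(triisopropylsilyloxy)phenyl]butane-1,3-dione | COc1ccc(C(C(=O)C(F)(F)F)C(=O)c2c(OC)cc(O[Si](C(C)C)(C(C)C)C(C)C)cc2OC)c(O[Si](C(C)C)(C(C)C)C(C)C)c1C/C=C(\C)CCC=C(C)C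
F10 | step 10 | 5-(tert-butyldimethylsilyloxy)-7-(triisopropylsilyloxy)-3-[3-geranyl-4-methoxy-2-(triisopropylsilyloxy)phenyl]chroman-4-one (C3 configuration eroded) | COc1ccc(C2COc3cc(O[Si](C(C)C)(C(C)C)C(C)C)cc(O[Si](C)(C)C(C)(C)C)c3C2=O)c(O[Si](C(C)C)(C(C)C)C(C)C)c1C/C=C(\C)CCC=C(C)C
F11 | step 10 | (3S,4S)-5-(tert-butyldimethylsilyloxy)-7-(triisopropylsilyloxy)-3-[3-geranyl-4-methoxy-2-(triisopropylsilyloxy)phenyl]chroman-4-ol | COc1ccc([C@H]2COc3cc(O[Si](C(C)C)(C(C)C)C(C)C)cc(O[Si](C)(C)C(C)(C)C)c3[C@H]2O)c(O[Si](C(C)C)(C(C)C)C(C)C)c1C/C=C(\C)CCC=C(C)C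
F12 | step 10 | (3S)-5-(tert-butyldimethylsilyloxy)-7-(triisopropylsilyloxy)-3-[3-geranyl-4-methoxy-2-(triisopropylsilyloxy)phenyl]chroman-4-one | COc1ccc([C@H]2COc3cc(O[Si](C(C)C)(C(C)C)C(C)C)cc(O[Si](C)(C)C(C)(C)C)c3C2=O)c(O[Si](C(C)C)(C(C)C)C(C)C)c1C/C=C(\C)CCC=C(C)C
A1 | alternative 1 | 6-{5-[3-geranyl-4-methoxy-2-(methoxymethoxy)phenyl]-2,4-dioxo-6-(triisopropylsilyloxy)hexyl}-2,2-dimethyl-4H-1,3-dioxin-4-one (racemic) | CC1(C)OC(=O)C=C(CC(=O)CC(=O)C(CO[Si](C(C)C)(C(C)C)C(C)C)c2ccc(OC)c(C/C=C(\C)CCC=C(C)C)c2OCOC)O1
A2 | alternative 1 | 2-[3-geranyl-4-methoxy-2-(methoxymethoxy)phenyl]-3-(triisopropylsilyloxy)-1-(2,4,6-trihydroxyphenyl)propan-1-one (racemic) | COc1ccc(C(CO[Si](C(C)C)(C(C)C)C(C)C)C(=O)c2c(O)cc(O)cc2O)c(OCOC)c1C/C=C(\C)CCC=C(C)C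
A3 | alternative 2 | 2,4-bis(tert-butyldimethylsilyloxy)-6-{2-(3-geranyl-2-hydroxy-4-methoxyphenyl)-2-[(4-methylphenyl)sulfonyl]ethoxy}benzaldehyde (racemic) | O=Cc1c(O[Si](C)(C)C(C)(C)C)cc(O[Si](C)(C)C(C)(C)C)cc1OCC(c1ccc(OC)c(C/C=C(\C)CCC=C(C)C)c1O)S(=O)(=O)c1ccc(C)cc1
A4 | alternative 2 | (3S)-5,7-bis(tert-butyldimethylsilyloxy)-3-(3-geranyl-2-hydroxy-4-methoxyphenyl)chroman-4-one | COc1ccc([C@H]2COc3cc(O[Si](C)(C)C(C)(C)C)cc(O[Si](C)(C)C(C)(C)C)c3C2=O)c(O)c1C/C=C(\C)CCC=C(C)C
A5 | alternative 3 | (2S)-3-[3,5-bis(tert-butyldimethylsilyloxy)-2-iodophenoxy]-2-[3-geranyl-4-methoxy-2-(tert-butyldimethylsilyloxy)phenyl]-N-methoxy-N-methylpropanamide | CON(C)C(=O)[C@H](COc1cc(O[Si](C)(C)C(C)(C)C)cc(O[Si](C)(C)C(C)(C)C)c1I)c1ccc(OC)c(C/C=C(\C)CCC=C(C)C)c1O[Si](C)(C)C(C)(C)C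
A6 | alternative 3 | (3S)-5,7-bis(tert-butyldimethylsilyloxy)-3-[3-geranyl-4-methoxy-2-(tert-butyldimethylsilyloxy)phenyl]chroman-4-one | COc1ccc([C@H]2COc3cc(O[Si](C)(C)C(C)(C)C)cc(O[Si](C)(C)C(C)(C)C)c3C2=O)c(O[Si](C)(C)C(C)(C)C)c1C/C=C(\C)CCC=C(C)C
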